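**Strategy**

Everything rests on disconnecting the aryl ketone bond C4–C4a of ring C. The key step exploits that C4a is the only ring A carbon ortho to the ring oxygen O1 that is not taken by the C8 prenyl group, and that the acyl carbon C4 hangs from O1 through C2 and C3: an iodine parked on C4a is exchanged for lithium and the aryllithium acylates the tethered Weinreb amide (Parham cyclization), closing the pyranone in one cold, acid-free operation that spares the (R)-epoxide, the prenyl alkene and the C2 stereocentre. The precursor is an open-chain (S)-3-aryl-3-(2-iodoaryloxy)propanoic Weinreb amide, assembled by iridium-catalysed asymmetric allylic etherification.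

Key step: step 13

Abbreviations: TIPS = tri(propan-2-yl)silyl; prenyl = 3-methylbut-2-en-1-yl; ArA = 2-iodo-6-prenyl-3,5-bis(TIPS-oxy)phenyl; ArB = 3-{[(2R)-3,3-dimethyloxiran-2-yl]methyl}-4-(TIPS-oxy)phenyl.

Assumption: the (Sa,Sc,Sc) enantiomer of the phosphoramidite ligand is taken to give the (S) ether in step 9, the usual sense of this catalyst with aryl-substituted allyl carbonates; the mirror-image ligand would be used if the sense proved opposite.

Assumption: (E)-3-(tributylstannyl)prop-2-en-1-ol, the D-fructose-derived Shi ketone and the phosphoramidite ligand are taken as purchasable reagents.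

**Route**

Step 1
Reactants: 1 phloroglucinol
Product: 2 2-prenylphloroglucinol
Conditions: prenyl bromide (0.5 equiv), DBU (0.5 equiv), THF, 0 °C → rt; excess 1 recovered
Reagents that add atoms: prenyl bromide (1-bromo-3-methylbut-2-ene), CC(C)=CCBr
Why: C-alkylation of the ambident phloroglucinol anion (Friedel–Crafts-type allylation of a strongly enolised arene) with the phenol in excess should give mainly the mono-C-prenyl compound.

Step 2
Reactants: 2 2-prenylphloroglucinol
Product: 3 2-iodo-4-prenylbenzene-1,3,5-triol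
Conditions: NIS (1.0 equiv), THF, −78 °C, dark
Reagents that add atoms: N-iodosuccinimide, O=C1CCC(=O)N1I
Why: Electrophilic aromatic iodination with one equivalent of reagent at low temperature should hit one of the two symmetry-equivalent free positions of the very electron-rich ring faster than the iodonium source engages the prenyl alkene.

Step 3
Reactants: 3 2-iodo-4-prenylbenzene-1,3,5-triol
Product: 4 2-iodo-6-prenyl-3,5-bis(TIPS-oxy)phenol
Conditions: TIPSCl (2.1 equiv), imidazole, DMF, 0 °C
Reagents that add atoms: chlorotri(propan-2-yl)silane (TIPSCl), CC(C)[Si](Cl)(C(C)C)C(C)C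
Why: Silyl ether formation with the bulky chlorosilane should take the two hydroxyls that carry a single ortho substituent and leave the hydroxyl flanked by iodine and the prenyl group free.

Step 4
Reactants: 5 4-bromophenol
Product: 6 4-bromo-2-prenylphenol
Conditions: NaH, toluene, 0 °C; prenyl bromide, rt
Reagents that add atoms: prenyl bromide (1-bromo-3-methylbut-2-ene), CC(C)=CCBr
Why: Ortho-C-alkylation of a sodium phenoxide held as a tight ion pair in a non-polar solvent places the prenyl group next to oxygen, the para position being blocked by bromine.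

Step 5
Reactants: 6 4-bromo-2-prenylphenol
Product: 7 TIPS ether of 4-bromo-2-prenylphenol
Conditions: TIPSCl, imidazole, DMF, rt
Reagents that add atoms: chlorotri(propan-2-yl)silane (TIPSCl), CC(C)[Si](Cl)(C(C)C)C(C)C
Why: Standard silyl ether formation masks the phenol against the oxidant, the bases and the organometallic reagents of the later steps.

Step 6
Reactants: 7 TIPS ether of 4-bromo-2-prenylphenol
Product: 8 (R)-epoxide, (4-bromo-2-{[(2R)-3,3-dimethyloxiran-2-yl]methyl}phenoxy)-TIPS
Conditions: 1,2:4,5-di-O-isopropylidene-β-D-erythro-2,3-hexodiulo-2,6-pyranose (D-fructose-derived Shi ketone, 0.3 equiv), Oxone (2KHSO5·KHSO4·K2SO4), K2CO3, Bu4NHSO4, MeCN–CH2(OMe)2 / aq. Na2B4O7–Na2EDTA buffer (pH 10.5), 0 °C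
Reagents that add atoms: potassium peroxymonosulfate (active part of Oxone), [K+].[O-]S(=O)(=O)OO
Why: Shi asymmetric epoxidation, in which the chiral dioxirane from the D-fructose-derived ketone attacks the trisubstituted alkene through the spiro transition state, should set the (R) configuration at the epoxide carbon while aryl bromide and silyl ether stay inert.

Step 7
Reactants: 8 (R)-epoxide aryl bromide
Product: 9 (E)-cinnamyl alcohol, (2E)-3-ArB-prop-2-en-1-ol
Conditions: (E)-Bu3SnCH=CHCH2OH (1.2 equiv), Pd(PPh3)4 (5 mol %), toluene, 100 °C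
Reagents that add atoms: (E)-3-(tributylstannyl)prop-2-en-1-ol, CCCC[Sn](CCCC)(CCCC)/C=C/CO
Why: Stille coupling of the aryl bromide with the (E)-alkenylstannane proceeds with retention of alkene geometry under neutral conditions that epoxide and silyl ether tolerate.

Step 8
Reactants: 9 (E)-cinnamyl alcohol
Product: 10 (E)-cinnamyl methyl carbonate
Conditions: ClCO2Me, pyridine, CH2Cl2, 0 °C
Reagents that add atoms: methyl chloroformate, COC(Cl)=O
Why: Acylation of the primary allylic alcohol with the chloroformate installs the carbonate leaving group needed for ionisation by iridium.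

Step 9
Reactants: 4 2-iodo-6-prenyl-3,5-bis(TIPS-oxy)phenol, 10 (E)-cinnamyl methyl carbonate
Product: 12 (S)-branched ether ArA–O–CH(ArB)–CH=CH2, via sodium aryloxide 11 (not isolated)
Conditions: 4, NaH, THF, 0 °C; then 10, [Ir(cod)Cl]2 (2 mol %), (Sa,Sc,Sc)-O,O'-(1,1'-binaphthalene-2,2'-diyl) N,N-bis(1-phenylethyl)phosphoramidite (4 mol %, pre-activated with n-PrNH2), THF, 50 °C
Reagents that add atoms: none
Why: Iridium-catalysed asymmetric allylic etherification, in which the cyclometalated iridium phosphoramidite ionises the carbonate and the aryloxide attacks the aryl-bearing allyl terminus, should give the branched ether and set C2 as (S) under control of the ligand.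

Step 10
Reactants: 12 (S)-branched allyl aryl ether
Product: 14 (3S)-3-ArB-3-(ArA-oxy)propan-1-ol, via B-alkyl-9-BBN adduct 13 (not isolated)
Conditions: 9-BBN (9-borabicyclo[3.3.1]nonane, 1.5 equiv), THF, 0 °C → rt; then 30% H2O2, aq. NaOAc, 0 °C
Reagents that add atoms: hydrogen peroxide, OO
Why: Anti-Markovnikov hydroboration–oxidation with the bulky borane should select the monosubstituted alkene over the trisubstituted prenyl alkene, boron on C4 has no β-oxygen to eliminate, and the buffered oxidation spares silyl ethers, epoxide and the C2 centre.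

Step 11
Reactants: 14 (3S)-3-ArB-3-(ArA-oxy)propan-1-ol
Product: 16 (3S)-3-ArB-3-(ArA-oxy)propanoic acid, via aldehyde 15 (not isolated)
Conditions: TEMPO (2,2,6,6-tetramethylpiperidin-1-oxyl, 0.2 equiv), PhI(OAc)2 (2.2 equiv), MeCN–pH 7 phosphate buffer (1:1), 0 °C → rt
Reagents that add atoms: water, O
Why: TEMPO-catalysed oxidation with PhI(OAc)2 in buffered aqueous acetonitrile takes the primary alcohol through the aldehyde hydrate to the acid without touching alkene, epoxide, aryl iodide or silyl ethers.

Step 12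
Reactants: 16 (3S)-3-ArB-3-(ArA-oxy)propanoic acid
Product: 17 Weinreb amide, (3S)-N-methoxy-N-methyl-3-ArB-3-(ArA-oxy)propanamide
Conditions: MeNHOMe·HCl, EDC·HCl, HOBt (cat.), N-methylmorpholine, CH2Cl2, 0 °C → rt
Reagents that add atoms: N,O-dimethylhydroxylamine hydrochloride, CNOC.Cl
Why: Carbodiimide-mediated amide coupling with only a weak amine base gives the Weinreb amide without enolisation and therefore without β-elimination of the aryloxide.

Step 13
Reactants: 17 Weinreb amide
Product: 20 tris-TIPS ether of the target flavanone, via aryllithium 18 (not isolated), via lithium hemiaminal 19 (not isolated)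
Conditions: t-BuLi (2.1 equiv), THF, −78 °C, 15 min; sat. aq. NH4Cl, −78 °C → rt
Reagents that add atoms: none
Why: Iodine–lithium exchange at C4a, which is faster than addition of tert-butyllithium to the amide or deprotonation at C3, gives aryllithium 18, whose carbanion adds to the tethered Weinreb carbonyl C4 to give the N-methoxy-chelated lithium hemiaminal 19, and this persists until the cold quench and then collapses to the ketone. The closest known reaction type is the Parham cyclization, the anionic cycloacylation of an aryl halide onto a Weinreb amide. Ring C is closed in the 6-exo-trig mode. No stereocentre is created in the product (C4 of 19 is transient), and the C2 and epoxide centres are untouched because the chelated intermediate blocks enolisation and with it retro-oxa-Michael opening. The step needs site selectivity, secured by the iodine fixed on C4a and the prenyl group blocking C8, and chemoselectivity over epoxide, silyl ethers and prenyl alkene, secured by the −78 °C anionic conditions. Migration of the C5 silyl group onto the lithiated carbon is held back by the bulk of the TIPS group and the speed of the six-membered acyl transfer.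

Step 14
Reactants: 20 tris-TIPS ether of the target flavanone
Product: 21 target CNP0324151.1
Conditions: Bu4NF (TBAF, 3.5 equiv), AcOH (3.5 equiv), THF, 0 °C
Reagents that add atoms: none
Why: Fluoride-mediated cleavage of the three aryl silyl ethers, buffered with acetic acid so that no free phenoxide builds up, should release the phenols without epoxide opening by the neighbouring 4'-oxygen and without the base-induced ring opening of the flavanone that would racemise C2.

**Compound list**

1 | phloroglucinol (benzene-1,3,5-triol) | Oc1cc(O)cc(O)c1 | starting material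
2 | 2-(3-methylbut-2-en-1-yl)benzene-1,3,5-triol | CC(C)=CCc1c(O)cc(O)cc1O | intermediate
3 | 2-iodo-4-(3-methylbut-2-en-1-yl)benzene-1,3,5-triol | CC(C)=CCc1c(O)cc(O)c(I)c1O | intermediate
4 | 2-iodo-6-(3-methylbut-2-en-1-yl)-3,5-bis(TIPS-oxy)phenol | CC(C)=CCc1c(O[Si](C(C)C)(C(C)C)C(C)C)cc(O[Si](C(C)C)(C(C)C)C(C)C)c(I)c1O | intermediate
5 | 4-bromophenol | Oc1ccc(Br)cc1 | starting material
6 | 4-bromo-2-(3-methylbut-2-en-1-yl)phenol | CC(C)=CCc1cc(Br)ccc1O | intermediate
7 | [4-bromo-2-(3-methylbut-2-en-1-yl)phenoxy]tri(propan-2-yl)silane | CC(C)=CCc1cc(Br)ccc1O[Si](C(C)C)(C(C)C)C(C)C | intermediate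
8 | (4-bromo-2-{[(2R)-3,3-dimethyloxiran-2-yl]methyl}phenoxy)tri(propan-2-yl)silane | Brc1ccc(O[Si](C(C)C)(C(C)C)C(C)C)c(C[C@H]2OC2(C)C)c1 | intermediate
9 | (2E)-3-(3-{[(2R)-3,3-dimethyloxiran-2-yl]methyl}-4-(TIPS-oxy)phenyl)prop-2-en-1-ol | OC/C=C/c1ccc(O[Si](C(C)C)(C(C)C)C(C)C)c(C[C@H]2OC2(C)C)c1 | intermediate
10 | (2E)-3-(3-{[(2R)-3,3-dimethyloxiran-2-yl]methyl}-4-(TIPS-oxy)phenyl)prop-2-en-1-yl methyl carbonate | COC(=O)OC/C=C/c1ccc(O[Si](C(C)C)(C(C)C)C(C)C)c(C[C@H]2OC2(C)C)c1 | intermediate
11 | sodium 2-iodo-6-(3-methylbut-2-en-1-yl)-3,5-bis(TIPS-oxy)phenolate (formed in the flask) | [Na+].[O-]c1c(I)c(O[Si](C(C)C)(C(C)C)C(C)C)cc(O[Si](C(C)C)(C(C)C)C(C)C)c1CC=C(C)C | intermediate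
12 | 1-iodo-2-{[(1S)-1-(3-{[(2R)-3,3-dimethyloxiran-2-yl]methyl}-4-(TIPS-oxy)phenyl)prop-2-en-1-yl]oxy}-3-(3-methylbut-2-en-1-yl)-4,6-bis(TIPS-oxy)benzene | C=C[C@H](Oc1c(I)c(O[Si](C(C)C)(C(C)C)C(C)C)cc(O[Si](C(C)C)(C(C)C)C(C)C)c1CC=C(C)C)c1ccc(O[Si](C(C)C)(C(C)C)C(C)C)c(C[C@H]2OC2(C)C)c1 | intermediate
13 | adduct of 12 with 9-BBN, boron on the terminal carbon (formed in the flask) | C(C[C@H](Oc1c(I)c(O[Si](C(C)C)(C(C)C)C(C)C)cc(O[Si](C(C)C)(C(C)C)C(C)C)c1CC=C(C)C)c1ccc(O[Si](C(C)C)(C(C)C)C(C)C)c(C[C@H]2OC2(C)C)c1)B1C2CCCC1CCC2 | intermediate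
14 | (3S)-3-(3-{[(2R)-3,3-dimethyloxiran-2-yl]methyl}-4-(TIPS-oxy)phenyl)-3-[2-iodo-6-(3-methylbut-2-en-1-yl)-3,5-bis(TIPS-oxy)phenoxy]propan-1-ol | OCC[C@H](Oc1c(I)c(O[Si](C(C)C)(C(C)C)C(C)C)cc(O[Si](C(C)C)(C(C)C)C(C)C)c1CC=C(C)C)c1ccc(O[Si](C(C)C)(C(C)C)C(C)C)c(C[C@H]2OC2(C)C)c1 | intermediate
15 | the corresponding (3S)-propanal (formed in the flask in step 11) | O=CC[C@H](Oc1c(I)c(O[Si](C(C)C)(C(C)C)C(C)C)cc(O[Si](C(C)C)(C(C)C)C(C)C)c1CC=C(C)C)c1ccc(O[Si](C(C)C)(C(C)C)C(C)C)c(C[C@H]2OC2(C)C)c1 | intermediate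
16 | the corresponding (3S)-propanoic acid | OC(=O)C[C@H](Oc1c(I)c(O[Si](C(C)C)(C(C)C)C(C)C)cc(O[Si](C(C)C)(C(C)C)C(C)C)c1CC=C(C)C)c1ccc(O[Si](C(C)C)(C(C)C)C(C)C)c(C[C@H]2OC2(C)C)c1 | intermediate
17 | the corresponding (3S)-N-methoxy-N-methylpropanamide (Weinreb amide) | CON(C)C(=O)C[C@H](Oc1c(I)c(O[Si](C(C)C)(C(C)C)C(C)C)cc(O[Si](C(C)C)(C(C)C)C(C)C)c1CC=C(C)C)c1ccc(O[Si](C(C)C)(C(C)C)C(C)C)c(C[C@H]2OC2(C)C)c1 | intermediate
18 | aryllithium, iodine of 17 replaced by lithium (formed in the flask) | CON(C)C(=O)C[C@H](Oc1c([Li])c(O[Si](C(C)C)(C(C)C)C(C)C)cc(O[Si](C(C)C)(C(C)C)C(C)C)c1CC=C(C)C)c1ccc(O[Si](C(C)C)(C(C)C)C(C)C)c(C[C@H]2OC2(C)C)c1 | intermediate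
19 | lithium salt of the cyclic C4 hemiaminal, (2S)-4-[methoxy(methyl)amino]chroman-4-olate, both C4 epimers (formed in the flask) | CC(C)=CCc1c(O[Si](C(C)C)(C(C)C)C(C)C)cc(O[Si](C(C)C)(C(C)C)C(C)C)c2c1O[C@H](c1ccc(O[Si](C(C)C)(C(C)C)C(C)C)c(C[C@H]3OC3(C)C)c1)CC2(O[Li])N(C)OC | intermediate
20 | (2S)-2-(3-{[(2R)-3,3-dimethyloxiran-2-yl]methyl}-4-(TIPS-oxy)phenyl)-8-(3-methylbut-2-en-1-yl)-5,7-bis(TIPS-oxy)-2,3-dihydro-4H-chromen-4-one | CC(C)=CCc1c(O[Si](C(C)C)(C(C)C)C(C)C)cc(O[Si](C(C)C)(C(C)C)C(C)C)c2c1O[C@H](c1ccc(O[Si](C(C)C)(C(C)C)C(C)C)c(C[C@H]3OC3(C)C)c1)CC2=O | intermediate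
21 | (2S)-2-(3-{[(2R)-3,3-dimethyloxiran-2-yl]methyl}-4-hydroxyphenyl)-5,7-dihydroxy-8-(3-methylbut-2-en-1-yl)-2,3-dihydro-4H-chromen-4-one (CNP0324151.1) | CC(C)=CCc1c(O)cc(O)c2c1O[C@H](c1ccc(O)c(C[C@H]3OC3(C)C)c1)CC2=O | target

**Step count and risks**

Total step count: 14. Longest linear sequence: 11 steps (4-bromophenol to target, steps 4–14).

Steps most likely to fail:

Step 9. The doubly ortho-substituted aryloxide may attack the allyliridium intermediate too slowly, so that isomerisation to the linear ether or loss of enantiopurity through reversible ionisation of the branched product takes over. Fallback (sets out from 8, returns to the route at 17): a Mitsunobu etherification with inversion replaces the allylic substitution. Bromine–lithium exchange on 8 (t-BuLi, THF, −78 °C) and trapping with methyl chloroformate should give the methyl benzoate F1. Claisen condensation of F1 with the lithium enolate of N-methoxy-N-methylacetamide should give the β-keto Weinreb amide F2. Noyori asymmetric transfer hydrogenation of F2 with RuCl[(R,R)-TsDPEN](p-cymene) and sodium formate in water–CH2Cl2 should give the (R)-β-hydroxy Weinreb amide F3. Mitsunobu coupling of F3 with phenol 4 (PPh3, DIAD, toluene, 0 °C) inverts the carbinol carbon and should give 17 directly. This way is two steps shorter from 8 but carries the risk of elimination to the cinnamamide, which is why it is held in reserve.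

Step 13. Proton transfer to the lithiated carbon, migration of the neighbouring silyl group onto it, or addition of the alkyllithium to the amide may outrun ring closure. Fallback (sets out from 14, returns at 20): the same C4–C4a bond is closed under non-basic, chromium-mediated conditions. Alcohol 14 is oxidised with Dess–Martin periodinane (NaHCO3, CH2Cl2) to aldehyde 15, isolated this time. An intramolecular Nozaki–Hiyama–Kishi reaction of the aryl iodide with the aldehyde (CrCl2, NiCl2 cat., DMF, rt) should give the chroman-4-ol F4 as a mixture of C4 epimers. Dess–Martin oxidation of F4 gives 20.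

Step 3. Site selectivity of the silylation may be lost, with the third hydroxyl also silylated or one of the wanted ones left free. Fallback (sets out from 1, returns at 4): the silyl ethers are put on first and the two ortho substituents are then brought in under the direction of the single free hydroxyl. Phloroglucinol 1 is silylated with two equivalents of TIPSCl (imidazole, DMF) to the 3,5-bis(TIPS-oxy)phenol F5, separated from mono- and tris-silyl ethers. NIS should iodinate F5 ortho to the hydroxyl, the para position lying between two silyloxy groups, to give the 2-iodo-3,5-bis(TIPS-oxy)phenol F6. Ortho-C-prenylation of the sodium phenoxide of F6 (NaH, toluene, prenyl bromide) at the only free ortho position gives 4.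

Further compounds
F1 | step 9 | methyl 3-{[(2R)-3,3-dimethyloxiran-2-yl]methyl}-4-(TIPS-oxy)benzoate | COC(=O)c1ccc(O[Si](C(C)C)(C(C)C)C(C)C)c(C[C@H]2OC2(C)C)c1
F2 | step 9 | 3-(3-{[(2R)-3,3-dimethyloxiran-2-yl]methyl}-4-(TIPS-oxy)phenyl)-N-methoxy-N-methyl-3-oxopropanamide | CON(C)C(=O)CC(=O)c1ccc(O[Si](C(C)C)(C(C)C)C(C)C)c(C[C@H]2OC2(C)C)c1
F3 | step 9 | (3R)-3-(3-{[(2R)-3,3-dimethyloxiran-2-yl]methyl}-4-(TIPS-oxy)phenyl)-3-hydroxy-N-methoxy-N-methylpropanamide | CON(C)C(=O)C[C@@H](O)c1ccc(O[Si](C(C)C)(C(C)C)C(C)C)c(C[C@H]2OC2(C)C)c1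
F4 | step 13 | (2S)-2-(3-{[(2R)-3,3-dimethyloxiran-2-yl]methyl}-4-(TIPS-oxy)phenyl)-8-(3-methylbut-2-en-1-yl)-5,7-bis(TIPS-oxy)chroman-4-ol, both C4 epimers | CC(C)=CCc1c(O[Si](C(C)C)(C(C)C)C(C)C)cc(O[Si](C(C)C)(C(C)C)C(C)C)c2c1O[C@H](c1ccc(O[Si](C(C)C)(C(C)C)C(C)C)c(C[C@H]3OC3(C)C)c1)CC2O
F5 | step 3 | 3,5-bis(TIPS-oxy)phenol | Oc1cc(O[Si](C(C)C)(C(C)C)C(C)C)cc(O[Si](C(C)C)(C(C)C)C(C)C)c1
F6 | step 3 | 2-iodo-3,5-bis(TIPS-oxy)phenol | Oc1cc(O[Si](C(C)C)(C(C)C)C(C)C)cc(O[Si](C(C)C)(C(C)C)C(C)C)c1I
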